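## Retrosynthetic overview

1. The C5–Cl bond is made last by electrophilic chlorination; just before it the pyran ring closes by cyclodehydration of a δ‑hydroxy enedione (O2–C3 bond).
2. The cyclohexenone ring (C4a=C5) comes from ring‑closing metathesis of an acyclic vinyl ketone bearing a 1,1‑disubstituted alkene.
3. Key disconnection C3–C4: an intermolecular boron aldol joins a methyl ketone fragment (carrying C7, C8, C8a) to a side‑chain enal carrying the oxolane and the tertiary carbinol.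
4. Methyl ketone fragment: Seebach alkylation of (S)‑lactic acid sets C7, an Evans syn aldol of a crotonyl imide sets C8/C8a, and a Wacker oxidation gives the ketone.
5. Enal fragment: Brown crotylation, hydroboration and cyclisation build the oxolane; chelation‑controlled alkynylation sets the carbinol. Ring order: oxolane, then cyclohexenone, then pyran.

Assumption: locants C1–C8a are those of the isochromen‑6‑one core; the carbinol made in the coupling aldol (later C3) is uncontrolled, is carried as both epimers (left undefined in the SMILES of 36–41) and is removed by oxidation in step 29.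

## Route

**Side‑chain enal**

Step 1
Reactants: 1 methyl pyruvate
Product: 2 methyl 2,2-dimethoxypropanoate
Conditions: HC(OMe)3, MeOH, H2SO4 (cat.), reflux
Reagents that add atoms: trimethyl orthoformate, COC(OC)OC
Why: Acid‑catalysed ketalisation with the orthoester as methoxy source and water scavenger masks the future acetyl group and makes the derived aldehyde non‑enolisable.

Step 2
Reactants: 2 methyl 2,2-dimethoxypropanoate
Product: 3 2,2-dimethoxypropanal
Conditions: iBu2AlH, CH2Cl2, −78 °C; used as a cold solution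
Reagents that add atoms: none
Why: Partial ester reduction works because the α‑alkoxy‑chelated aluminium hemiacetal is stable at −78 °C and releases the aldehyde only on work‑up.

Step 3
Reactants: 3 2,2-dimethoxypropanal
Product: 4 (3S,4S)-2,2-dimethoxy-4-methylhex-5-en-3-ol
Conditions: trans-2-butene, n-BuLi, KOtBu, THF, −78 → −45 °C; (−)-Ipc2BOMe [from (+)-α-pinene], BF3·OEt2, −78 °C; then 3, −78 °C; NaOH, H2O2
Reagents that add atoms: (E)-crotyl-B(Ipc)2, made in the flask from trans-2-butene (C/C=C/C), C/C=C/CB([C@@H]1C[C@@H]2C[C@H]([C@H]1C)C2(C)C)[C@@H]1C[C@@H]2C[C@H]([C@H]1C)C2(C)C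
Why: Brown crotylboration through a chair Zimmerman–Traxler transition state turns the E‑crotyl geometry into the anti relationship, and the Ipc groups direct addition to the Si face, setting both oxolane stereocentres as (3S,4S).

Step 4
Reactants: 4 (3S,4S)-2,2-dimethoxy-4-methylhex-5-en-3-ol
Product: 6 (3S,4S)-5,5-dimethoxy-3-methylhexane-1,4-diol, via alkylborane 5 (not isolated)
Conditions: 9-BBN, THF, 0 °C → rt; then NaOH, H2O2, 0 °C → rt
Reagents that add atoms: hydrogen peroxide, OO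
Why: Hydroboration–oxidation with 9-BBN is anti‑Markovnikov at the terminal alkene and the oxidation proceeds with retention, so no stereocentre is touched.

Step 5
Reactants: 6 (3S,4S)-5,5-dimethoxy-3-methylhexane-1,4-diol
Product: 8 (2S,3S)-2-(1,1-dimethoxyethyl)-3-methyloxolane, via monotosylate 7 (not isolated)
Conditions: TsCl, Et3N, DMAP (cat.), THF, 0 °C → rt; then KOtBu, 0 °C → rt
Reagents that add atoms: none
Why: Selective sulfonylation of the primary alcohol followed by intramolecular Williamson etherification (5‑exo‑tet) breaks no bond at either stereocentre, so the anti alcohol becomes the trans‑2,3‑disubstituted oxolane.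

Step 6
Reactants: 8 (2S,3S)-2-(1,1-dimethoxyethyl)-3-methyloxolane
Product: 9 1-[(2S,3S)-3-methyloxolan-2-yl]ethan-1-one
Conditions: 1 M HCl, THF/H2O, rt
Reagents that add atoms: water, O
Why: Acid‑catalysed ketal hydrolysis frees the acetyl group; the trans arrangement is the thermodynamic one, so any enolisation at C2 is harmless.

Step 7
Reactants: 9 1-[(2S,3S)-3-methyloxolan-2-yl]ethan-1-one; 10 3,3-diethoxyprop-1-yne
Product: 12 (2S)-5,5-diethoxy-2-[(2S,3S)-3-methyloxolan-2-yl]pent-3-yn-2-ol, via alkynylmagnesium bromide 11 (not isolated)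
Conditions: 10, EtMgBr, THF, 0 → 40 °C; then 9, −78 → 0 °C; aq. NH4Cl
Reagents that add atoms: none
Why: Chelation‑controlled (Cram chelate) Grignard addition: magnesium bridges the carbonyl and ring oxygens and the alkynyl group attacks from the face of the C2–H, giving the (S)‑carbinol.

Step 8
Reactants: 12 (2S)-5,5-diethoxy-2-[(2S,3S)-3-methyloxolan-2-yl]pent-3-yn-2-ol
Product: 13 (2S,3E)-5,5-diethoxy-2-[(2S,3S)-3-methyloxolan-2-yl]pent-3-en-2-ol
Conditions: LiAlH4, THF, 0 °C → reflux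
Reagents that add atoms: none
Why: Hydroxyl‑directed trans‑hydroalumination of the propargylic alcohol gives only the E‑alkene after protonolysis, and the acetal is inert to hydride.

Step 9
Reactants: 13 (2S,3E)-5,5-diethoxy-2-[(2S,3S)-3-methyloxolan-2-yl]pent-3-en-2-ol
Product: 14 (2E,4S)-4-hydroxy-4-[(2S,3S)-3-methyloxolan-2-yl]pent-2-enal
Conditions: 5% aq. citric acid, THF, rt
Reagents that add atoms: water, O
Why: Mild acetal hydrolysis through a conjugated oxocarbenium ion gives the E‑enal, which cannot cyclise onto the γ‑hydroxyl and leaves the tertiary alcohol untouched.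

Step 10
Reactants: 14 (2E,4S)-4-hydroxy-4-[(2S,3S)-3-methyloxolan-2-yl]pent-2-enal
Product: 15 (2E,4S)-4-[(2S,3S)-3-methyloxolan-2-yl]-4-[(triethylsilyl)oxy]pent-2-enal
Conditions: TESOTf, 2,6-lutidine, CH2Cl2, −78 °C
Reagents that add atoms: triethylsilyl triflate, CC[Si](CC)(CC)OS(=O)(=O)C(F)(F)F
Why: Silyl triflate silylation of the hindered tertiary alcohol; the enal has no enolisable γ‑hydrogen, so only the hydroxyl reacts.

**Aldehyde carrying C7**

Step 11
Reactants: 16 (S)-lactic acid; 17 pivalaldehyde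
Product: 18 (2S,5S)-2-tert-butyl-5-methyl-1,3-dioxolan-4-one
Conditions: TsOH·H2O (cat.), H2SO4 (cat.), pentane, reflux (Dean–Stark); recrystallisation at −78 °C
Reagents that add atoms: none
Why: Seebach acetalisation (self‑regeneration of stereocentres) gives mainly the cis dioxolanone, which is brought to ≥96:4 by low‑temperature crystallisation.

Step 12
Reactants: 18 (2S,5S)-2-tert-butyl-5-methyl-1,3-dioxolan-4-one
Product: 20 (2S,5R)-5-[(benzyloxy)methyl]-2-tert-butyl-5-methyl-1,3-dioxolan-4-one, via lithium enolate 19 (not isolated)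
Conditions: LiN(iPr)2, THF, −78 °C; then BnOCH2Cl, −78 → −30 °C
Reagents that add atoms: benzyl chloromethyl ether, ClCOCc1ccccc1
Why: Seebach enolate alkylation occurs anti to the tert‑butyl group, so the electrophile replaces the original hydrogen with retention and fixes the quaternary C7 centre.

Step 13
Reactants: 20 (2S,5R)-5-[(benzyloxy)methyl]-2-tert-butyl-5-methyl-1,3-dioxolan-4-one
Product: 21 (2R)-3-(benzyloxy)-2-hydroxy-N-methoxy-N,2-dimethylpropanamide
Conditions: MeNH(OMe)·HCl, iPrMgCl, THF, −20 → 0 °C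
Reagents that add atoms: N,O-dimethylhydroxylamine hydrochloride, CNOC.Cl
Why: Weinreb aminolysis of the activated acylal lactone; the hemiacetal leaving group collapses to pivalaldehyde and the quaternary centre is not involved.

Step 14
Reactants: 21 (2R)-3-(benzyloxy)-2-hydroxy-N-methoxy-N,2-dimethylpropanamide
Product: 22 (2R)-3-(benzyloxy)-N-methoxy-N,2-dimethyl-2-[(triethylsilyl)oxy]propanamide
Conditions: TESOTf, 2,6-lutidine, CH2Cl2, 0 °C → rt
Reagents that add atoms: triethylsilyl triflate, CC[Si](CC)(CC)OS(=O)(=O)C(F)(F)F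
Why: Silyl triflate silylation is strong enough for the tertiary alcohol and gives a group removable by fluoride at the end.

Step 15
Reactants: 22 (2R)-3-(benzyloxy)-N-methoxy-N,2-dimethyl-2-[(triethylsilyl)oxy]propanamide
Product: 23 (2R)-3-hydroxy-N-methoxy-N,2-dimethyl-2-[(triethylsilyl)oxy]propanamide
Conditions: H2 (1 atm), 10% Pd/C, EtOAc, rt
Reagents that add atoms: none
Why: Hydrogenolysis of the benzyl ether under neutral conditions in EtOAc leaves the silyl ether and the N–O bond intact.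

Step 16
Reactants: 23 (2R)-3-hydroxy-N-methoxy-N,2-dimethyl-2-[(triethylsilyl)oxy]propanamide
Product: 24 (2R)-N-methoxy-N,2-dimethyl-3-oxo-2-[(triethylsilyl)oxy]propanamide
Conditions: Dess–Martin periodinane, NaHCO3, CH2Cl2, 0 °C → rt
Reagents that add atoms: none
Why: Dess–Martin oxidation of the neopentyl alcohol gives an aldehyde with no α‑hydrogen, so the C7 centre cannot epimerise.

**Methyl ketone fragment**

Step 17
Reactants: 25 (4R)-4-benzyl-1,3-oxazolidin-2-one; 26 (E)-but-2-enoyl chloride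
Product: 28 (4R)-4-benzyl-3-[(2E)-but-2-enoyl]-1,3-oxazolidin-2-one, via lithium oxazolidinide 27 (not isolated)
Conditions: n-BuLi, THF, −78 °C; then 26, −78 → 0 °C
Reagents that add atoms: none
Why: N‑Acylation of the lithiated Evans auxiliary is fast at −78 °C and avoids conjugate addition to the crotonyl group.

Step 18
Reactants: 28 (4R)-4-benzyl-3-[(2E)-but-2-enoyl]-1,3-oxazolidin-2-one; 24 (2R)-N-methoxy-N,2-dimethyl-3-oxo-2-[(triethylsilyl)oxy]propanamide
Product: 30 Evans syn aldol adduct (2R,3R,4R), via boron dienolate 29 (not isolated)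
Conditions: Bu2BOTf, Et3N, CH2Cl2, −78 → 0 °C; then 24, −78 → 0 °C; pH 7 buffer, MeOH, H2O2
Reagents that add atoms: none
Why: Evans syn aldol of the crotonate imide: the (Z)‑boron dienolate reacts at its α‑carbon through a Zimmerman–Traxler chair under auxiliary control, setting C8 (R) and C8a with the vinyl group as the future C4a.

Step 19
Reactants: 30 Evans syn aldol adduct
Product: 31 C8 tert-butyldimethylsilyl ether of 30
Conditions: TBSOTf, 2,6-lutidine, CH2Cl2, −78 → 0 °C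
Reagents that add atoms: tert-butyldimethylsilyl triflate, CC(C)(C)[Si](C)(C)OS(=O)(=O)C(F)(F)F
Why: Silylation of the hindered secondary alcohol blocks retro‑aldol cleavage and silyl migration in the next step.

Step 20
Reactants: 31 C8 silyl ether
Product: 32 primary alcohol (2R,3R,4S)
Conditions: NaBH4, THF/H2O (4:1), 0 °C → rt
Reagents that add atoms: none
Why: Reductive removal of the auxiliary: borohydride reduces the activated imide carbonyl to the C1 alcohol while the hindered Weinreb amide is inert, and the α‑vinyl centre is not epimerised.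

Step 21
Reactants: 32 primary alcohol
Product: 33 bis(tert-butyldimethylsilyl) ether (2R,3R,4S)
Conditions: TBSCl, imidazole, DMF, rt
Reagents that add atoms: tert-butyldimethylsilyl chloride, CC(C)(C)[Si](C)(C)Cl
Why: Standard silylation of the primary alcohol that will later become the pyran oxygen.

Step 22
Reactants: 33 bis(tert-butyldimethylsilyl) ether
Product: 34 methyl ketone (2R,3R,4S)
Conditions: PdCl2 (10 mol%), CuCl, O2 (1 atm), DMF/H2O (7:1), rt
Reagents that add atoms: water, O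
Why: Tsuji–Wacker oxidation converts the terminal vinyl group with Markovnikov selectivity into the C4a methyl ketone under non‑basic conditions that leave the α‑centre C8a intact.

**Fragment union and endgame**

Step 23
Reactants: 34 methyl ketone; 15 (2E,4S)-4-[(2S,3S)-3-methyloxolan-2-yl]-4-[(triethylsilyl)oxy]pent-2-enal
Product: 36 coupled β-hydroxy ketone (both C3 epimers), via boron enolate 35 (not isolated)
Conditions: (c-C6H11)2BCl, Et3N, Et2O, −78 → 0 °C; then 15, −78 → −20 °C; pH 7 buffer, MeOH, H2O2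
Reagents that add atoms: none
Why: Key boron‑mediated aldol reaction: kinetic enolisation occurs only at the methyl group and the enolate adds 1,2 to the enal, forming the C3–C4 bond; the new carbinol need not be controlled.

Step 24
Reactants: 36 coupled β-hydroxy ketone
Product: 37 C3 triethylsilyl ether
Conditions: TESOTf, 2,6-lutidine, CH2Cl2, −78 °C
Reagents that add atoms: triethylsilyl triflate, CC[Si](CC)(CC)OS(=O)(=O)C(F)(F)F
Why: Silylation prevents retro‑aldol and β‑elimination and gives the only secondary triethylsilyl ether, which can later be removed selectively.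

Step 25
Reactants: 37 C3 triethylsilyl ether
Product: 38 C4a methylidene compound
Conditions: Cp2TiMe2, toluene, 65 °C, dark
Reagents that add atoms: dimethyltitanocene, [CH3-].[CH3-].[Ti+4].c1cc[cH-]c1.c1cc[cH-]c1
Why: Petasis methylenation is non‑basic, so the ketone is methylenated without epimerising C8a or eliminating the three β‑silyloxy groups, and the hindered Weinreb amide reacts more slowly.

Step 26
Reactants: 38 C4a methylidene compound
Product: 39 vinyl ketone
Conditions: CH2=CHMgBr, THF, 0 °C → rt; inverse quench into cold aq. NH4Cl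
Reagents that add atoms: vinylmagnesium bromide, C=C[Mg]Br
Why: Weinreb ketone synthesis: the stable magnesium chelate stops at single addition and gives the C6 enone carrying C5.

Step 27
Reactants: 39 vinyl ketone
Product: 40 cyclohexenone (4S,5R,6R)
Conditions: RuCl2(=CH-C6H4-2-OiPr)(H2IMes) (second-generation Hoveyda–Grubbs catalyst, 10 mol%), toluene (0.005 M), 80 °C
Reagents that add atoms: none
Why: Ring‑closing metathesis between the vinyl ketone and the 1,1‑disubstituted alkene forms the six‑membered ring with the C4a=C5 bond; the doubly flanked side‑chain alkene does not take part.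

Step 28
Reactants: 40 cyclohexenone
Product: 41 C3 alcohol
Conditions: PPTS (cat.), MeOH/CH2Cl2 (1:3), 0 °C
Reagents that add atoms: none
Why: Selective acid‑catalysed methanolysis removes the only secondary triethylsilyl ether, while the tertiary triethylsilyl and the tert‑butyldimethylsilyl ethers are far slower.

Step 29
Reactants: 41 C3 alcohol
Product: 42 silyl-protected enedione
Conditions: Dess–Martin periodinane, NaHCO3, CH2Cl2, 0 °C → rt
Reagents that add atoms: none
Why: Dess–Martin oxidation of the single free hydroxyl gives the C3 ketone and removes the uncontrolled stereocentre.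

Step 30
Reactants: 42 silyl-protected enedione
Product: 44 (7R,8R,8aS)-7,8-dihydroxy-3-{(1E,3S)-3-hydroxy-3-[(2S,3S)-3-methyloxolan-2-yl]but-1-en-1-yl}-7-methyl-1,7,8,8a-tetrahydro-6H-isochromen-6-one, via hydroxy enedione 43 (not isolated)
Conditions: HF·pyridine, pyridine, THF, 0 °C → rt
Reagents that add atoms: none
Why: Global desilylation frees the C1 hydroxyl, which forms the six‑membered hemiketal at C3 and dehydrates through the acidic C4 position to the conjugated dienol ether (cyclodehydration); buffered fluoride avoids base at C8a.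

Step 31
Reactants: 44 dechloro isochromenone
Product: 45 (7R,8R,8aS)-5-chloro-7,8-dihydroxy-3-{(1E,3S)-3-hydroxy-3-[(2S,3S)-3-methyloxolan-2-yl]but-1-en-1-yl}-7-methyl-1,7,8,8a-tetrahydro-6H-isochromen-6-one
Conditions: NCS (1.05 equiv), MeCN, 0 °C → rt, dark
Reagents that add atoms: N-chlorosuccinimide, ClN1C(=O)CCC1=O
Why: Electrophilic chlorination at C5, the terminal nucleophilic carbon of the O2–C3=C4–C4a=C5 dienol ether and α to the ketone, as in 5‑chloro‑azaphilone chemistry; no stereocentre is touched.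

## Compound list

1 | methyl pyruvate | CC(=O)C(=O)OC | starting material
2 | methyl 2,2-dimethoxypropanoate | COC(=O)C(C)(OC)OC | intermediate
3 | 2,2-dimethoxypropanal | CC(OC)(OC)C=O | intermediate
4 | (3S,4S)-2,2-dimethoxy-4-methylhex-5-en-3-ol | C[C@@H](C=C)[C@H](O)C(C)(OC)OC | intermediate
5 | 9-[(3S,4S)-4-hydroxy-5,5-dimethoxy-3-methylhexyl]-9-borabicyclo[3.3.1]nonane | C[C@@H](CCB1C2CCCC1CCC2)[C@H](O)C(C)(OC)OC | intermediate (not isolated)
6 | (3S,4S)-5,5-dimethoxy-3-methylhexane-1,4-diol | C[C@@H](CCO)[C@H](O)C(C)(OC)OC | intermediate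
7 | (3S,4S)-4-hydroxy-5,5-dimethoxy-3-methylhexyl 4-methylbenzenesulfonate | C[C@@H](CCOS(=O)(=O)c1ccc(C)cc1)[C@H](O)C(C)(OC)OC | intermediate (not isolated)
8 | (2S,3S)-2-(1,1-dimethoxyethyl)-3-methyloxolane | C[C@H]1CCO[C@@H]1C(C)(OC)OC | intermediate
9 | 1-[(2S,3S)-3-methyloxolan-2-yl]ethan-1-one | C[C@H]1CCO[C@@H]1C(C)=O | intermediate
10 | 3,3-diethoxyprop-1-yne | C#CC(OCC)OCC | starting material
11 | (3,3-diethoxyprop-1-yn-1-yl)magnesium bromide | CCOC(OCC)C#C[Mg]Br | intermediate (not isolated)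
12 | (2S)-5,5-diethoxy-2-[(2S,3S)-3-methyloxolan-2-yl]pent-3-yn-2-ol | C[C@H]1CCO[C@@H]1[C@@](C)(O)C#CC(OCC)OCC | intermediate
13 | (2S,3E)-5,5-diethoxy-2-[(2S,3S)-3-methyloxolan-2-yl]pent-3-en-2-ol | C[C@H]1CCO[C@@H]1[C@@](C)(O)/C=C/C(OCC)OCC | intermediate
14 | (2E,4S)-4-hydroxy-4-[(2S,3S)-3-methyloxolan-2-yl]pent-2-enal | C[C@H]1CCO[C@@H]1[C@@](C)(O)/C=C/C=O | intermediate
15 | (2E,4S)-4-[(2S,3S)-3-methyloxolan-2-yl]-4-[(triethylsilyl)oxy]pent-2-enal | C[C@H]1CCO[C@@H]1[C@@](C)(O[Si](CC)(CC)CC)/C=C/C=O | intermediate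
16 | (S)-lactic acid | C[C@H](O)C(O)=O | starting material
17 | pivalaldehyde | CC(C)(C)C=O | starting material
18 | (2S,5S)-2-tert-butyl-5-methyl-1,3-dioxolan-4-one | C[C@@H]1O[C@H](C(C)(C)C)OC1=O | intermediate
19 | lithium (2S)-2-tert-butyl-5-methyl-1,3-dioxol-4-olate | [Li+].CC1=C([O-])O[C@@H](C(C)(C)C)O1 | intermediate (not isolated)
20 | (2S,5R)-5-[(benzyloxy)methyl]-2-tert-butyl-5-methyl-1,3-dioxolan-4-one | C[C@]1(COCc2ccccc2)O[C@H](C(C)(C)C)OC1=O | intermediate
21 | (2R)-3-(benzyloxy)-2-hydroxy-N-methoxy-N,2-dimethylpropanamide | CON(C)C(=O)[C@](C)(O)COCc1ccccc1 | intermediate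
22 | (2R)-3-(benzyloxy)-N-methoxy-N,2-dimethyl-2-[(triethylsilyl)oxy]propanamide | CON(C)C(=O)[C@](C)(O[Si](CC)(CC)CC)COCc1ccccc1 | intermediate
23 | (2R)-3-hydroxy-N-methoxy-N,2-dimethyl-2-[(triethylsilyl)oxy]propanamide | CON(C)C(=O)[C@](C)(O[Si](CC)(CC)CC)CO | intermediate
24 | (2R)-N-methoxy-N,2-dimethyl-3-oxo-2-[(triethylsilyl)oxy]propanamide | CON(C)C(=O)[C@](C)(O[Si](CC)(CC)CC)C=O | intermediate
25 | (4R)-4-benzyl-1,3-oxazolidin-2-one | O=C1N[C@H](Cc2ccccc2)CO1 | starting material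
26 | (E)-but-2-enoyl chloride | C/C=C/C(Cl)=O | starting material
27 | lithium (4R)-4-benzyl-2-oxo-1,3-oxazolidin-3-ide | [Li+].O=C1[N-][C@H](Cc2ccccc2)CO1 | intermediate (not isolated)
28 | (4R)-4-benzyl-3-[(2E)-but-2-enoyl]-1,3-oxazolidin-2-one | C/C=C/C(=O)N1[C@H](Cc2ccccc2)COC1=O | intermediate
29 | (4R)-4-benzyl-3-[(1Z)-1-[(dibutylboranyl)oxy]buta-1,3-dien-1-yl]-1,3-oxazolidin-2-one | C=C/C=C(\OB(CCCC)CCCC)N1[C@H](Cc2ccccc2)COC1=O | intermediate (not isolated)
30 | (2R,3R,4R)-4-{[(4R)-4-benzyl-2-oxo-1,3-oxazolidin-3-yl]carbonyl}-3-hydroxy-N-methoxy-N,2-dimethyl-2-[(triethylsilyl)oxy]hex-5-enamide | CON(C)C(=O)[C@](C)(O[Si](CC)(CC)CC)[C@H](O)[C@@H](C=C)C(=O)N1[C@H](Cc2ccccc2)COC1=O | intermediate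
31 | (2R,3R,4R)-4-{[(4R)-4-benzyl-2-oxo-1,3-oxazolidin-3-yl]carbonyl}-3-[(tert-butyldimethylsilyl)oxy]-N-methoxy-N,2-dimethyl-2-[(triethylsilyl)oxy]hex-5-enamide | CON(C)C(=O)[C@](C)(O[Si](CC)(CC)CC)[C@H](O[Si](C)(C)C(C)(C)C)[C@@H](C=C)C(=O)N1[C@H](Cc2ccccc2)COC1=O | intermediate
32 | (2R,3R,4S)-3-[(tert-butyldimethylsilyl)oxy]-4-(hydroxymethyl)-N-methoxy-N,2-dimethyl-2-[(triethylsilyl)oxy]hex-5-enamide | CON(C)C(=O)[C@](C)(O[Si](CC)(CC)CC)[C@H](O[Si](C)(C)C(C)(C)C)[C@@H](C=C)CO | intermediate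
33 | (2R,3R,4S)-3-[(tert-butyldimethylsilyl)oxy]-4-{[(tert-butyldimethylsilyl)oxy]methyl}-N-methoxy-N,2-dimethyl-2-[(triethylsilyl)oxy]hex-5-enamide | CON(C)C(=O)[C@](C)(O[Si](CC)(CC)CC)[C@H](O[Si](C)(C)C(C)(C)C)[C@@H](C=C)CO[Si](C)(C)C(C)(C)C | intermediate
34 | (2R,3R,4S)-3-[(tert-butyldimethylsilyl)oxy]-4-{[(tert-butyldimethylsilyl)oxy]methyl}-N-methoxy-N,2-dimethyl-5-oxo-2-[(triethylsilyl)oxy]hexanamide | CON(C)C(=O)[C@](C)(O[Si](CC)(CC)CC)[C@H](O[Si](C)(C)C(C)(C)C)[C@@H](C(C)=O)CO[Si](C)(C)C(C)(C)C | intermediate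
35 | dicyclohexylboron enolate of 34 (boron on the C5 oxygen, terminal C5=C6 enol) | CON(C)C(=O)[C@](C)(O[Si](CC)(CC)CC)[C@H](O[Si](C)(C)C(C)(C)C)[C@@H](C(=C)OB(C1CCCCC1)C1CCCCC1)CO[Si](C)(C)C(C)(C)C | intermediate (not isolated)
36 | (2R,3R,4S,8E,10S)-3-[(tert-butyldimethylsilyl)oxy]-4-{[(tert-butyldimethylsilyl)oxy]methyl}-7-hydroxy-N-methoxy-N,2-dimethyl-10-[(2S,3S)-3-methyloxolan-2-yl]-5-oxo-2,10-bis[(triethylsilyl)oxy]undec-8-enamide, both C7 epimers | CON(C)C(=O)[C@](C)(O[Si](CC)(CC)CC)[C@H](O[Si](C)(C)C(C)(C)C)[C@@H](C(=O)CC(O)/C=C/[C@](C)(O[Si](CC)(CC)CC)[C@H]1OCC[C@@H]1C)CO[Si](C)(C)C(C)(C)C | intermediate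
37 | 7-O-triethylsilyl ether of 36: (2R,3R,4S,8E,10S)-…-5-oxo-2,7,10-tris[(triethylsilyl)oxy]undec-8-enamide, both C7 epimers | CON(C)C(=O)[C@](C)(O[Si](CC)(CC)CC)[C@H](O[Si](C)(C)C(C)(C)C)[C@@H](C(=O)CC(O[Si](CC)(CC)CC)/C=C/[C@](C)(O[Si](CC)(CC)CC)[C@H]1OCC[C@@H]1C)CO[Si](C)(C)C(C)(C)C | intermediate
38 | 5-methylidene analogue of 37: (2R,3R,4S,8E,10S)-…-5-methylidene-2,7,10-tris[(triethylsilyl)oxy]undec-8-enamide, both C7 epimers | CON(C)C(=O)[C@](C)(O[Si](CC)(CC)CC)[C@H](O[Si](C)(C)C(C)(C)C)[C@@H](C(=C)CC(O[Si](CC)(CC)CC)/C=C/[C@](C)(O[Si](CC)(CC)CC)[C@H]1OCC[C@@H]1C)CO[Si](C)(C)C(C)(C)C | intermediate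
39 | (4R,5R,6S,10E,12S)-5-[(tert-butyldimethylsilyl)oxy]-6-{[(tert-butyldimethylsilyl)oxy]methyl}-4-methyl-7-methylidene-12-[(2S,3S)-3-methyloxolan-2-yl]-4,9,12-tris[(triethylsilyl)oxy]trideca-1,10-dien-3-one, both C9 epimers | C=CC(=O)[C@](C)(O[Si](CC)(CC)CC)[C@H](O[Si](C)(C)C(C)(C)C)[C@@H](C(=C)CC(O[Si](CC)(CC)CC)/C=C/[C@](C)(O[Si](CC)(CC)CC)[C@H]1OCC[C@@H]1C)CO[Si](C)(C)C(C)(C)C | intermediate
40 | (4S,5R,6R)-5-[(tert-butyldimethylsilyl)oxy]-4-{[(tert-butyldimethylsilyl)oxy]methyl}-6-methyl-3-{(3E,5S)-5-[(2S,3S)-3-methyloxolan-2-yl]-2,5-bis[(triethylsilyl)oxy]hex-3-en-1-yl}-6-[(triethylsilyl)oxy]cyclohex-2-en-1-one, both side-chain C2 epimers | O=C1C=C(CC(O[Si](CC)(CC)CC)/C=C/[C@](C)(O[Si](CC)(CC)CC)[C@H]2OCC[C@@H]2C)[C@@H](CO[Si](C)(C)C(C)(C)C)[C@@H](O[Si](C)(C)C(C)(C)C)[C@@]1(C)O[Si](CC)(CC)CC | intermediate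
41 | side-chain C2 alcohol of 40 (2-hydroxy-5-[(triethylsilyl)oxy]hex-3-en-1-yl side chain), both epimers | O=C1C=C(CC(O)/C=C/[C@](C)(O[Si](CC)(CC)CC)[C@H]2OCC[C@@H]2C)[C@@H](CO[Si](C)(C)C(C)(C)C)[C@@H](O[Si](C)(C)C(C)(C)C)[C@@]1(C)O[Si](CC)(CC)CC | intermediate
42 | (4S,5R,6R)-5-[(tert-butyldimethylsilyl)oxy]-4-{[(tert-butyldimethylsilyl)oxy]methyl}-6-methyl-3-{(3E,5S)-5-[(2S,3S)-3-methyloxolan-2-yl]-2-oxo-5-[(triethylsilyl)oxy]hex-3-en-1-yl}-6-[(triethylsilyl)oxy]cyclohex-2-en-1-one | O=C1C=C(CC(=O)/C=C/[C@](C)(O[Si](CC)(CC)CC)[C@H]2OCC[C@@H]2C)[C@@H](CO[Si](C)(C)C(C)(C)C)[C@@H](O[Si](C)(C)C(C)(C)C)[C@@]1(C)O[Si](CC)(CC)CC | intermediate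
43 | (4S,5R,6R)-5,6-dihydroxy-3-{(3E,5S)-5-hydroxy-5-[(2S,3S)-3-methyloxolan-2-yl]-2-oxohex-3-en-1-yl}-4-(hydroxymethyl)-6-methylcyclohex-2-en-1-one | O=C1C=C(CC(=O)/C=C/[C@](C)(O)[C@H]2OCC[C@@H]2C)[C@@H](CO)[C@@H](O)[C@@]1(C)O | intermediate (not isolated)
44 | (7R,8R,8aS)-7,8-dihydroxy-3-{(1E,3S)-3-hydroxy-3-[(2S,3S)-3-methyloxolan-2-yl]but-1-en-1-yl}-7-methyl-1,7,8,8a-tetrahydro-6H-isochromen-6-one | C[C@H]1CCO[C@@H]1[C@@](C)(O)/C=C/C1=CC2=CC(=O)[C@](C)(O)[C@H](O)[C@@H]2CO1 | intermediate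
45 | (7R,8R,8aS)-5-chloro-7,8-dihydroxy-3-{(1E,3S)-3-hydroxy-3-[(2S,3S)-3-methyloxolan-2-yl]but-1-en-1-yl}-7-methyl-1,7,8,8a-tetrahydro-6H-isochromen-6-one | C[C@H]1CCO[C@@H]1[C@@](C)(O)/C=C/C1=CC2=C(Cl)C(=O)[C@](C)(O)[C@H](O)[C@@H]2CO1 | target

## Step count and risks

Total steps: 31. Longest linear sequence: 20 steps from (S)-lactic acid (steps 11–16, 18–22, 23–31).

**Step 7 (diastereoselectivity of the chelation‑controlled alkynylation).** Alkynyl Grignard reagents chelate less well than alkyl ones, so the ratio at the tertiary carbinol may be modest. The fallback sets the carbinol by reagent control and sets out from 9. Horner–Wadsworth–Emmons olefination (triethyl phosphonoacetate, NaH, THF) gives ethyl (2E)-3-[(2S,3S)-3-methyloxolan-2-yl]but-2-enoate F1. Reduction with iBu2AlH gives (2E)-3-[(2S,3S)-3-methyloxolan-2-yl]but-2-en-1-ol F2. Sharpless asymmetric epoxidation (Ti(OiPr)4, D-(−)-diethyl tartrate, tBuOOH, 4 Å sieves, −20 °C) gives [(2R,3R)-3-methyl-3-[(2S,3S)-3-methyloxolan-2-yl]oxiran-2-yl]methanol F3. Iodination (I2, PPh3, imidazole) gives (2S,3R)-2-(iodomethyl)-3-methyl-3-[(2S,3S)-3-methyloxolan-2-yl]oxirane F4. Reductive epoxide opening with Zn dust in EtOH gives (2S)-2-[(2S,3S)-3-methyloxolan-2-yl]but-3-en-2-ol F5. Cross‑metathesis with (E)-crotonaldehyde (second-generation Hoveyda–Grubbs catalyst) comes back to the route at 14.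

**Step 22 (Wacker oxidation of a congested vinyl group flanked by two silyloxy‑bearing carbons).** It may be slow or give some aldehyde. The fallback sets out from 33. Ozonolysis (O3, CH2Cl2, −78 °C; PPh3) gives (2R,3R,4S)-3-[(tert-butyldimethylsilyl)oxy]-4-{[(tert-butyldimethylsilyl)oxy]methyl}-N-methoxy-N,2-dimethyl-5-oxo-2-[(triethylsilyl)oxy]pentanamide F6. Aldehyde‑selective methyl addition with MeTi(OiPr)3 gives the 5-hydroxyhexanamide F7 as a mixture of C5 epimers. Dess–Martin oxidation comes back to the route at 34.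

**Step 27 (ring‑closing metathesis of a hindered, electron‑poor vinyl ketone with a 1,1‑disubstituted alkene).** The fallback closes the ring on the more reactive allylic alcohol and oxidises afterwards; it sets out from 38. Reduction of the Weinreb amide with iBu2AlH gives the aldehyde F8. Addition of CH2=CHMgBr gives the vinyl carbinol F9 (C3 epimers of the tridecadiene chain). Ring‑closing metathesis with the same ruthenium catalyst gives the cyclohexenol F10. Selective removal of the secondary triethylsilyl ether (PPTS, MeOH, 0 °C) gives the bis‑allylic diol F11. Dess–Martin oxidation of both allylic alcohols comes back to the route at 42.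

## Further compounds

F1 | step 7 | ethyl (2E)-3-[(2S,3S)-3-methyloxolan-2-yl]but-2-enoate | C[C@H]1CCO[C@@H]1/C(C)=C/C(=O)OCC
F2 | step 7 | (2E)-3-[(2S,3S)-3-methyloxolan-2-yl]but-2-en-1-ol | C[C@H]1CCO[C@@H]1/C(C)=C/CO
F3 | step 7 | [(2R,3R)-3-methyl-3-[(2S,3S)-3-methyloxolan-2-yl]oxiran-2-yl]methanol | C[C@H]1CCO[C@@H]1[C@@]2(C)O[C@@H]2CO
F4 | step 7 | (2S,3R)-2-(iodomethyl)-3-methyl-3-[(2S,3S)-3-methyloxolan-2-yl]oxirane | C[C@H]1CCO[C@@H]1[C@@]2(C)O[C@@H]2CI
F5 | step 7 | (2S)-2-[(2S,3S)-3-methyloxolan-2-yl]but-3-en-2-ol | C[C@H]1CCO[C@@H]1[C@@](C)(O)C=C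
F6 | step 22 | (2R,3R,4S)-3-[(tert-butyldimethylsilyl)oxy]-4-{[(tert-butyldimethylsilyl)oxy]methyl}-N-methoxy-N,2-dimethyl-5-oxo-2-[(triethylsilyl)oxy]pentanamide | CON(C)C(=O)[C@](C)(O[Si](CC)(CC)CC)[C@H](O[Si](C)(C)C(C)(C)C)[C@@H](C=O)CO[Si](C)(C)C(C)(C)C
F7 | step 22 | (2R,3R,4R)-3-[(tert-butyldimethylsilyl)oxy]-4-{[(tert-butyldimethylsilyl)oxy]methyl}-5-hydroxy-N-methoxy-N,2-dimethyl-2-[(triethylsilyl)oxy]hexanamide, both C5 epimers | CON(C)C(=O)[C@](C)(O[Si](CC)(CC)CC)[C@H](O[Si](C)(C)C(C)(C)C)[C@@H](C(C)O)CO[Si](C)(C)C(C)(C)C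
F8 | step 27 | aldehyde from 38: 2-methyl-5-methylidene undec-8-enal bearing the same silyl ethers and oxolane, both C7 epimers | O=C[C@](C)(O[Si](CC)(CC)CC)[C@H](O[Si](C)(C)C(C)(C)C)[C@@H](C(=C)CC(O[Si](CC)(CC)CC)/C=C/[C@](C)(O[Si](CC)(CC)CC)[C@H]1OCC[C@@H]1C)CO[Si](C)(C)C(C)(C)C
F9 | step 27 | vinyl carbinol: trideca-1,10-dien-3-ol analogue of 39, C3 and C9 epimers | C=CC(O)[C@](C)(O[Si](CC)(CC)CC)[C@H](O[Si](C)(C)C(C)(C)C)[C@@H](C(=C)CC(O[Si](CC)(CC)CC)/C=C/[C@](C)(O[Si](CC)(CC)CC)[C@H]1OCC[C@@H]1C)CO[Si](C)(C)C(C)(C)C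
F10 | step 27 | cyclohex-2-en-1-ol analogue of 40 (ring carbinol in place of the ketone), epimeric at the ring carbinol and at side-chain C2 | OC1C=C(CC(O[Si](CC)(CC)CC)/C=C/[C@](C)(O[Si](CC)(CC)CC)[C@H]2OCC[C@@H]2C)[C@@H](CO[Si](C)(C)C(C)(C)C)[C@@H](O[Si](C)(C)C(C)(C)C)[C@@]1(C)O[Si](CC)(CC)CC
F11 | step 27 | bis-allylic diol: F10 with the side-chain C2 silyl ether removed, epimeric at both carbinols | OC1C=C(CC(O)/C=C/[C@](C)(O[Si](CC)(CC)CC)[C@H]2OCC[C@@H]2C)[C@@H](CO[Si](C)(C)C(C)(C)C)[C@@H](O[Si](C)(C)C(C)(C)C)[C@@]1(C)O[Si](CC)(CC)CC
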